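**Retrosynthetic overview**

1. Feature: in the upper 14-membered carbocycle (C1–C14) the C13 ketone has the methyl-bearing C11 at its β-position and plain C9H2–C10H2 beyond it. With a C9=C10 alkene put back, this is the γ,δ-unsaturated ketone retron of a Claisen shift that makes C11–C12 and breaks a C9–O bond.
2. Upper ring: 14-membered carbocycle ⇐ 12-membered exo-methylene cyclic enol ether (C13(=CH2)–O–C9, E-propenyl on C9) ⇐ Tebbe methylenation of the 12-membered lactone ⇐ seco acid.
3. Cyclohexene ring (C1, C14–C18) ⇐ Diels–Alder reaction of dienyne 31 with dihydropyranone 24. The C3–O–C13 lactone of 24 (C3 later becomes the ketone) is the tether that fixes C1, C14 and C18. 24 ⇐ iodide 13 + thioester 21 (C5–C6).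
4. Lower macrocycle (12 ring atoms through O24, spanned by the oxane) ⇐ C30–C31 aldol with oxane ketone 53 (from geraniol), then C20–C21 B-alkyl Suzuki macrocyclisation.
5. Ring order: dihydropyranone (temporary) → cyclohexene → 12-membered lactone → upper 14-membered carbocycle (key step) → lower macrocycle closed around the pre-made oxane.

Key step: step 29

**Remarks and assumptions**

- Backbone atoms are numbered C1–C31 (O24 = oxane oxygen) in the order of the target SMILES, starting at the quaternary ester carbon; these numbers are used for all intermediates.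
- C3 is kept as a silyl ether until step 48 because its oxygen is the lactone tether of the cycloaddition and a free 1,4-diketone is avoided; C6 is carried as a dioxolane.
- C31 is carried as an epimer mixture from step 41 to step 43 and is set in step 44.
- Compounds 25 and 27 and all unnumbered reagents are taken as commercial.

**Route**

Step 1
Reactants: 1 3-methylbutanoyl chloride; 2 (S)-4-benzyl-1,3-oxazolidin-2-one
Product: 3 (S)-4-benzyl-3-(3-methylbutanoyl)-1,3-oxazolidin-2-one
Conditions: n-BuLi, THF, −78 °C; then 1, −78 → 0 °C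
Reagents that add atoms: none
Why: N-acylation of the lithiated oxazolidinone by the acid chloride attaches the Evans auxiliary.

Step 2
Reactants: 3
Product: 4 (S)-4-benzyl-3-[(R)-2-(benzyloxymethyl)-3-methylbutanoyl]-1,3-oxazolidin-2-one
Conditions: TiCl4, i-Pr2NEt, CH2Cl2, 0 °C; BnOCH2Cl
Reagents that add atoms: benzyl chloromethyl ether, ClCOCc1ccccc1
Why: Evans alkylation of the chelated Z titanium enolate; the auxiliary benzyl group blocks one face, so C5 enters anti to it and sets C4.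

Step 3
Reactants: 4
Product: 5 (R)-2-(benzyloxymethyl)-3-methylbutanoic acid
Conditions: LiOH, H2O2, THF/H2O, 0 °C; Na2SO3
Reagents that add atoms: hydrogen peroxide, OO
Why: Hydroperoxide attacks the exocyclic imide carbonyl selectively and should cleave the auxiliary without epimerising C4.

Step 4
Reactants: 5
Product: 6 methyl (R)-4-(benzyloxymethyl)-5-methyl-3-oxohexanoate
Conditions: CDI, THF, rt; then MeO2CCH2CO2K, MgCl2, Et3N, rt → 40 °C
Reagents that add atoms: potassium methyl malonate, COC(=O)CC(=O)[O-].[K+]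
Why: Masamune–Claisen homologation: the acyl imidazolide acylates the magnesium malonate and decarboxylation gives the β-keto ester (C2, C1) under neutral conditions.

Step 5
Reactants: 6
Product: 7 methyl (3R,4R)-4-(benzyloxymethyl)-3-hydroxy-5-methylhexanoate
Conditions: RuCl2[(S)-BINAP] (1 mol%), H2 (50 atm), MeOH, 50 °C
Reagents that add atoms: none
Why: Noyori hydrogenation of the β-keto ester; the (S)-BINAP catalyst controls hydride delivery and should give the C3 carbinol (R), the centre that later steers the cycloaddition.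

Step 6
Reactants: 7
Product: 8 tert-butyl (5R,6R)-6-(benzyloxymethyl)-5-hydroxy-7-methyl-3-oxooctanoate
Conditions: t-BuOAc, LiN(i-Pr)2 (4 equiv each), THF, −78 → −30 °C
Reagents that add atoms: tert-butyl acetate, CC(=O)OC(C)(C)C
Why: Claisen condensation of the methyl ester with excess lithium enolate adds C14 and C13; the C3 alkoxide is tolerated.

Step 7
Reactants: 8
Product: 9 (6R)-6-[(2R)-1-(benzyloxy)-3-methylbutan-2-yl]-4-hydroxy-5,6-dihydro-2H-pyran-2-one
Conditions: TFA, CH2Cl2, 0 °C → rt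
Reagents that add atoms: none
Why: Acid cleaves the tert-butyl ester and lactonisation of the δ-hydroxy β-keto acid closes the C3–O–C13 lactone as the enolised dione.

Step 8
Reactants: 9
Product: 10 (2R)-2-[(2R)-1-(benzyloxy)-3-methylbutan-2-yl]-6-oxo-3,6-dihydro-2H-pyran-4-yl trifluoromethanesulfonate
Conditions: Tf2O, Et3N, CH2Cl2, −78 °C
Reagents that add atoms: trifluoromethanesulfonic anhydride, O=S(=O)(OS(=O)(=O)C(F)(F)F)C(F)(F)F
Why: O-sulfonylation of the vinylogous acid gives the enol triflate at C1.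

Step 9
Reactants: 10
Product: 11 methyl (2R)-2-[(2R)-1-(benzyloxy)-3-methylbutan-2-yl]-6-oxo-3,6-dihydro-2H-pyran-4-carboxylate
Conditions: Pd(OAc)2 (5 mol%), PPh3, CO (1 atm), MeOH, Et3N, DMF, rt
Reagents that add atoms: carbon monoxide, [C-]#[O+]; methanol, CO
Why: Palladium-catalysed methoxycarbonylation of the enol triflate installs the C1 methyl ester and makes the doubly activated dienophile alkene C1=C14.

Step 10
Reactants: 11
Product: 12 methyl (2R)-2-[(2R)-1-hydroxy-3-methylbutan-2-yl]-6-oxo-3,6-dihydro-2H-pyran-4-carboxylate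
Conditions: BCl3, CH2Cl2, −78 °C
Reagents that add atoms: none
Why: Lewis-acid debenzylation at low temperature spares the enoate, which hydrogenolysis would reduce.

Step 11
Reactants: 12
Product: 13 methyl (2R)-2-[(2S)-1-iodo-3-methylbutan-2-yl]-6-oxo-3,6-dihydro-2H-pyran-4-carboxylate
Conditions: I2, PPh3, imidazole, CH2Cl2, 0 °C
Reagents that add atoms: iodine, II
Why: Appel iodination of the primary C5 alcohol.

Step 12
Reactants: 14 methyl (R)-3-hydroxy-2-methylpropanoate
Product: 15 methyl (S)-3-iodo-2-methylpropanoate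
Conditions: I2, PPh3, imidazole, CH2Cl2, 0 °C
Reagents that add atoms: iodine, II
Why: Appel iodination; the C7 centre is not touched (the descriptor changes only by priority).

Step 13
Reactants: 15; 16 (E)-but-2-enoyl chloride
Product: 18 methyl (R,E)-2-methyl-4-oxohept-5-enoate, via alkylzinc iodide 17 (not isolated)
Conditions: Zn dust (TMSCl-activated), THF, 35 °C; then 16, Pd(PPh3)4 (3 mol%), 0 °C → rt
Reagents that add atoms: none
Why: Zinc insertion gives an ester-tolerant alkylzinc, and Negishi acylation with the enoyl chloride forms C8–C9 as the enone.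

Step 14
Reactants: 18
Product: 19 methyl (2R,4R,E)-4-hydroxy-2-methylhept-5-enoate
Conditions: (S)-2-methyl-CBS-oxazaborolidine (0.2 equiv), catecholborane, toluene, −78 °C
Reagents that add atoms: none
Why: Corey–Bakshi–Shibata reduction with the propenyl group as the large substituent should give the C9 carbinol (R) under catalyst control; the product is silylated at once to prevent lactonisation.

Step 15
Reactants: 19
Product: 20 methyl (2R,4R,E)-2-methyl-4-(triethylsilyloxy)hept-5-enoate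
Conditions: TESCl, imidazole, DMF, 0 °C
Reagents that add atoms: chlorotriethylsilane, CC[Si](Cl)(CC)CC
Why: Silylation of the secondary allylic alcohol with a group that can later be removed beside TBS and TIPS ethers.

Step 16
Reactants: 20
Product: 21 S-ethyl (2R,4R,E)-2-methyl-4-(triethylsilyloxy)hept-5-enethioate
Conditions: AlMe3, EtSH, CH2Cl2, 0 °C → rt
Reagents that add atoms: ethanethiol, CCS
Why: Dimethylaluminium thiolate converts the methyl ester directly into the thioester without enolising C7.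

Step 17
Reactants: 13; 21
Product: 23 methyl (2R)-2-[(3S,6R,8R,9E)-2,6-dimethyl-5-oxo-8-(triethylsilyloxy)undec-9-en-3-yl]-6-oxo-3,6-dihydro-2H-pyran-4-carboxylate, via alkylzinc iodide 22 (not isolated)
Conditions: Zn dust (activated), THF/DMA, 40 °C; then 21, PdCl2(PPh3)2 (5 mol%), toluene, rt
Reagents that add atoms: none
Why: Fukuyama coupling of the alkylzinc with the thioester forms C5–C6 as the ketone and tolerates the enoate, lactone and silyl ether without epimerising C7.

Step 18
Reactants: 23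
Product: 24 C6 1,3-dioxolane of 23 (dienophile)
Conditions: (TMSOCH2)2, TMSOTf (5 mol%), CH2Cl2, −78 → −30 °C
Reagents that add atoms: 1,2-bis(trimethylsilyloxy)ethane, C[Si](C)(C)OCCO[Si](C)(C)C
Why: Noyori ketalisation at low temperature protects the C6 ketone without epimerising C7 and leaves the conjugated lactone untouched.

Step 19
Reactants: 25 but-2-ynal
Product: 26 1,1-dibromopent-1-en-3-yne
Conditions: CBr4, PPh3, CH2Cl2, 0 °C
Reagents that add atoms: carbon tetrabromide, BrC(Br)(Br)Br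
Why: Corey–Fuchs dibromo-olefination makes C17 with two differentiable bromides.

Step 20
Reactants: 26; 27 isopropenylboronic acid pinacol ester
Product: 28 (Z)-3-bromo-2-methylhepta-1,3-dien-5-yne
Conditions: Pd(PPh3)4 (5 mol%), Cs2CO3, THF/H2O, rt
Reagents that add atoms: none
Why: Suzuki–Miyaura coupling of a 1,1-dibromoalkene occurs first at the bromide trans to the substituent, which puts the isopropenyl group (C15, C16) trans to C19.

Step 21
Reactants: 28
Product: 30 (Z)-2-(prop-1-en-2-yl)hex-2-en-4-yn-1-ol, via dienyl lithium 29 (not isolated)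
Conditions: t-BuLi (2.1 equiv), Et2O, −78 °C; then (CH2O)n, −78 → 0 °C
Reagents that add atoms: formaldehyde, C=O
Why: Bromine–lithium exchange with retention and trapping with formaldehyde install C31 cis to C19.

Step 22
Reactants: 30
Product: 31 triisopropylsilyl ether of 30 (diene)
Conditions: TIPSCl, imidazole, DMF, rt
Reagents that add atoms: chlorotriisopropylsilane, CC(C)[Si](Cl)(C(C)C)C(C)C
Why: Silylation of the primary allylic alcohol with a group that survives all steps up to step 39.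

Step 23
Reactants: 24; 31 (1.5 equiv)
Product: 32 cycloadduct: cyclohexene cis-fused to the C13–O–C3 δ-lactone; C1 CO2Me, C17 CH2OTIPS, C18 prop-1-ynyl, C6 dioxolane, C9 OTES
Conditions: toluene (1 M), BHT (cat.), 110 °C, sealed tube
Reagents that add atoms: none
Why: Thermal Diels–Alder reaction in which the unhindered termini C15 and C14 bond first (regiochemistry), the lactone ring lies endo (Alder rule, C19 cis to C2 and C13) and the diene adds to the lactone face anti to the C3 substituent, so that C1, C14 and C18 follow from C3.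

Step 24
Reactants: 32
Product: 34 vinyl iodide: as 32 with (E)-2-iodoprop-1-enyl on C18, via alkenylzirconocene 33 (not isolated)
Conditions: Cp2Zr(H)Cl (2 equiv), THF, rt; then I2, 0 °C
Reagents that add atoms: iodine, II
Why: Syn hydrozirconation places zirconium on the methyl-bearing alkyne carbon (away from the branched C18) and iodination with retention gives the E-C19=C20 iodide; esters and the lactone react much more slowly than the alkyne.

Step 25
Reactants: 34
Product: 37 C13 acid with C3 OTBS and C9 OTES, via lithium hydroxy carboxylate 35 (not isolated), via bis-silyl compound 36 (not isolated)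
Conditions: LiOH, THF/H2O, 0 °C → rt; dry; TBSOTf, 2,6-lutidine, CH2Cl2, −78 → 0 °C; then K2CO3, MeOH/H2O, 0 °C
Reagents that add atoms: lithium hydroxide, [Li+].[OH-]; tert-butyldimethylsilyl trifluoromethanesulfonate, CC(C)(C)[Si](C)(C)OS(=O)(=O)C(F)(F)F
Why: Hydroxide opens the δ-lactone at C13 while the neopentyl C1 methyl ester is spared; silylation of the salt and methanolysis of the silyl ester leave the C13 acid with the C3 hydroxyl blocked against relactonisation.

Step 26
Reactants: 37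
Product: 38 seco acid with free C9 hydroxyl
Conditions: PPTS, MeOH/CH2Cl2, 0 °C
Reagents that add atoms: none
Why: Mild acid methanolysis removes the secondary triethylsilyl ether and leaves the hindered TBS ether, the primary TIPS ether and the dioxolane.

Step 27
Reactants: 38
Product: 40 12-membered lactone (C13–O–C9) fused to the cyclohexene, via mixed anhydride 39 (not isolated)
Conditions: 2,4,6-Cl3C6H2COCl, Et3N, THF, rt; then DMAP, toluene, 60 °C, 1 mM, slow addition
Reagents that add atoms: none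
Why: Yamaguchi macrolactonisation; C2 and C13 are cis on the cyclohexene, so the ends of the seco acid are held close.

Step 28
Reactants: 40
Product: 41 exo-methylene macrocyclic enol ether (12-membered; C13(=CH2)–O–C9; E-propenyl on C9)
Conditions: Tebbe reagent Cp2Ti(μ-CH2)(μ-Cl)AlMe2 (1.2 equiv), pyridine, THF/toluene, −40 → 0 °C
Reagents that add atoms: Tebbe reagent, C[Al-]1(C)C[Ti](C2C=CC=C2)(C2C=CC=C2)[Cl+]1
Why: Tebbe methylenation of the lactone carbonyl; the C1 methyl ester sits on a fully substituted carbon (pivalate-like) and should react much more slowly with a small excess of reagent at low temperature.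

Step 29
Reactants: 41
Product: 42 upper-ring C13 ketone: 14-membered carbocycle with the new C11 methyl centre and an E-C9=C10 alkene
Conditions: o-xylene, Et3N (trace), 145 °C, sealed tube, base-washed glass
Reagents that add atoms: none
Why: The exo-methylene enol ether and the propenyl group make up an allyl vinyl ether (C12=C13–O–C9–C10=C11) that undergoes a concerted [3,3] sigmatropic Claisen shift through a chair, forming C11–C12 while C9–O breaks. The closest known reaction is the Claisen ring expansion of 2-methylene cyclic ethers that carry a 1-alkenyl group on the other α-carbon, made by Tebbe methylenation of alkenyl lactones. The upper 14-membered carbocycle closes by two-atom ring expansion of the existing 12-membered ether (the oxygen leaves the ring and C10, C11 and C12 enter it), not by cyclisation of an open chain. The new centre C11 is controlled by the C9 centre (R) and the E geometry of the propenyl group: bond formation is suprafacial on the allyl unit, and with the ring chain (C8) pseudo-equatorial on C9 this gives 11R in 42 (11S after saturation) together with E-C9=C10. The step needs the conformer with C8 equatorial, since the C8-axial conformer would give the Z alkene and the C11 epimer; the nine-atom tether between C13 and C9 is long enough to span the equatorial positions and C9 carries only H besides the tether. No other allyl vinyl ether is present, the only other 1,5-diene (C12=C13–C14–C15–C16=C17) could react only through a strained bridged boat ending at the fully substituted C17, and the vinyl iodide, silyl ethers, ester and ketal should be inert at 145 °C.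

Step 30
Reactants: 43 geraniol
Product: 44 (2R,3R)-2,3-epoxygeraniol
Conditions: Ti(OiPr)4 (5 mol%), D-(−)-diethyl tartrate (6 mol%), t-BuOOH, 4 Å MS, CH2Cl2, −20 °C
Reagents that add atoms: tert-butyl hydroperoxide, CC(C)(C)OO
Why: Sharpless asymmetric epoxidation of the allylic alcohol sets C28 (and C23 before inversion) under reagent control.

Step 31
Reactants: 44
Product: 46 (3S,4R)-4,8-dimethylnona-1,7-diene-3,4-diol, via terminal epoxide 45 (not isolated)
Conditions: Me3S+ I−, n-BuLi (4 equiv each), THF, −10 °C → rt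
Reagents that add atoms: trimethylsulfonium iodide, C[S+](C)C.[I-]
Why: Payne rearrangement (inversion at C23) exposes the terminal epoxide, which dimethylsulfonium methylide opens at C22; elimination gives the one-carbon-extended allylic alcohol (C21=C22) with C23 (S) and C28 (R).

Step 32
Reactants: 46
Product: 47 4-methoxybenzylidene acetal of 46 (acetal carbon as a mixture)
Conditions: 4-MeOC6H4CH(OMe)2, PPTS, CH2Cl2, rt
Reagents that add atoms: 4-methoxybenzaldehyde dimethyl acetal, COC(OC)c1ccc(OC)cc1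
Why: Acetal exchange ties the secondary and tertiary hydroxyls together so that they can be told apart in the next step.

Step 33
Reactants: 47
Product: 48 (3S,4R)-4-(4-methoxybenzyloxy)-4,8-dimethylnona-1,7-dien-3-ol
Conditions: i-Bu2AlH, CH2Cl2, −78 → 0 °C
Reagents that add atoms: none
Why: Reductive acetal opening; aluminium binds the less hindered secondary oxygen and cleaves its C–O bond, leaving the PMB group on the tertiary C28 oxygen and the C23 hydroxyl free.

Step 34
Reactants: 48
Product: 49 (2E,6R,7S)-7-hydroxy-6-(4-methoxybenzyloxy)-2,6-dimethylnona-2,8-dien-1-ol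
Conditions: SeO2 (0.3 equiv), t-BuOOH, salicylic acid (cat.), CH2Cl2, rt
Reagents that add atoms: tert-butyl hydroperoxide, CC(C)(C)OO
Why: Selenium dioxide allylic oxidation (ene, then [2,3] shift) hydroxylates the E methyl group of the trisubstituted alkene.

Step 35
Reactants: 49
Product: 51 oxane diol: (2S)-2-[(2R,5R,6S)-6-ethenyl-5-(4-methoxybenzyloxy)-5-methyloxan-2-yl]propane-1,2-diol, via (2S,3S)-epoxy alcohol 50 (not isolated)
Conditions: Ti(OiPr)4, L-(+)-diethyl tartrate, t-BuOOH, 4 Å MS, CH2Cl2, −25 °C; then CSA (cat.), rt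
Reagents that add atoms: tert-butyl hydroperoxide, CC(C)(C)OO
Why: Sharpless epoxidation of the primary allylic alcohol (the secondary vinyl carbinol is the slow-reacting partner) followed by 6-exo opening of the epoxide at C25 by the C23 hydroxyl with inversion gives the 2,6-trans oxane with C25 (R); the tertiary oxygen is blocked, so no oxolane can form.

Step 36
Reactants: 51
Product: 52 1-[(2R,5R,6S)-6-ethenyl-5-(4-methoxybenzyloxy)-5-methyloxan-2-yl]ethanone
Conditions: NaIO4, THF/H2O, 0 °C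
Reagents that add atoms: none
Why: Periodate cleavage of the 1,2-diol gives the methyl ketone (C29, C30) next to the ring oxygen.

Step 37
Reactants: 52
Product: 53 1-[(2R,5R,6S)-6-ethenyl-5-hydroxy-5-methyloxan-2-yl]ethanone
Conditions: DDQ, CH2Cl2/pH 7 buffer, 0 °C
Reagents that add atoms: none
Why: Oxidative removal of the PMB ether under buffered conditions that do not epimerise C25.

Step 38
Reactants: 42
Product: 54 saturated 14-membered C13 ketone (C9–C10 single bond)
Conditions: 2-nitrobenzenesulfonohydrazide, Et3N, CH2Cl2, rt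
Reagents that add atoms: none
Why: Diimide reduces the 1,2-disubstituted C9=C10 bond much faster than the trisubstituted vinyl iodide and the tetrasubstituted ring alkene, which removes the C9 stereochemical information after its transfer to C11.

Step 39
Reactants: 54
Product: 55 C31 primary allylic alcohol
Conditions: TBAF, AcOH, THF, 0 °C → rt
Reagents that add atoms: none
Why: Buffered fluoride removes the primary TIPS ether before the hindered secondary TBS ether at C3.

Step 40
Reactants: 55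
Product: 56 C31 enal
Conditions: MnO2, CH2Cl2, rt
Reagents that add atoms: none
Why: Chemoselective oxidation of the allylic alcohol.

Step 41
Reactants: 56; 53
Product: 58 aldol adduct as bis(trimethylsilyl) ether (C31 epimers), via lithium aldolate 57 (not isolated)
Conditions: 53, LiN(i-Pr)2 (2.1 equiv), THF, −78 °C; add 56; then TMSCl, Et3N, −78 → 0 °C
Reagents that add atoms: chlorotrimethylsilane, C[Si](C)(C)Cl
Why: Kinetic methyl-side lithium enolate of the methyl ketone adds to the aldehyde (far more electrophilic than the hindered C13 ketone) to form C30–C31; silyl capture prevents retro-aldol and later chelation by the C31 oxygen.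

Step 42
Reactants: 58
Product: 60 triol (tertiary C28 and C29 hydroxyls; secondary C31 hydroxyl as epimers), via magnesium alkoxide 59 (not isolated)
Conditions: MeMgBr, Et2O/CH2Cl2, −78 °C; then citric acid, MeOH, 0 °C
Reagents that add atoms: methylmagnesium bromide, C[Mg]Br
Why: Chelation-controlled Grignard addition (Cram chelate between the C29 carbonyl and the ring oxygen O24): methyl attacks anti to C26 and should set C29 (S); chelation also makes this ketone far more reactive than the C13 ketone.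

Step 43
Reactants: 60
Product: 61 C31 enone with free C29 hydroxyl
Conditions: Dess–Martin periodinane, NaHCO3, CH2Cl2, 0 °C
Reagents that add atoms: none
Why: The only secondary alcohol is oxidised, so both C31 epimers converge on one β-hydroxy enone.

Step 44
Reactants: 61
Product: 63 syn-1,3-diol with C31 (R), via boron chelate 62 (not isolated)
Conditions: Et2BOMe, THF/MeOH 4:1, −78 °C; NaBH4; AcOH, MeOH co-evaporation
Reagents that add atoms: none
Why: Narasaka–Prasad reduction: hydride adds axially to the six-membered boron chelate whose large C25 substituent is equatorial, giving the 1,3-syn diol (C31 R); the unchelated C13 ketone should not react at −78 °C.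

Step 45
Reactants: 63
Product: 65 bis-macrocycle: upper 14-membered carbocycle plus closed lower macrocycle (C28/C29/C31 hydroxyls free), via B-alkyl borane 64 (not isolated)
Conditions: 9-BBN-H (4 equiv), THF, 0 °C → rt; then Pd(dppf)Cl2 (10 mol%), AsPh3, Cs2CO3, DMF/THF/H2O, 50 °C, 1 mM, slow addition
Reagents that add atoms: none
Why: Anti-Markovnikov hydroboration of the terminal vinyl group and intramolecular B-alkyl Suzuki–Miyaura coupling with the E vinyl iodide form C20–C21 with retention of alkene geometry and close the lower macrocycle (12 ring atoms through O24).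

Step 46
Reactants: 65
Product: 66 C31 acetate
Conditions: Ac2O, pyridine, DMAP (cat.), CH2Cl2, 0 °C
Reagents that add atoms: acetic anhydride, CC(=O)OC(C)=O
Why: Only the secondary allylic hydroxyl is acylated under these conditions; the two tertiary hydroxyls stay free.

Step 47
Reactants: 66
Product: 67 C3 alcohol
Conditions: HF·pyridine, pyridine, THF, 0 °C → rt
Reagents that add atoms: none
Why: Buffered fluoride cleaves the hindered TBS ether without touching the acetate, the dioxolane or the tertiary alcohols.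

Step 48
Reactants: 67
Product: 68 C3 ketone with C6 still as dioxolane
Conditions: Dess–Martin periodinane, NaHCO3, CH2Cl2, 0 °C → rt
Reagents that add atoms: none
Why: Buffered oxidation of the single secondary alcohol should not epimerise C4.

Step 49
Reactants: 68
Product: 69 CNP0136131.1
Conditions: PPTS, acetone/H2O 10:1, 45 °C
Reagents that add atoms: water, O
Why: Mild hydrolysis of the dioxolane releases the C6 ketone below the acidity that would cause furan formation from the 1,4-diketone or ionise the allylic acetate.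

**Compound list**

1 | 3-methylbutanoyl chloride | CC(C)CC(Cl)=O | starting material
2 | (S)-4-benzyl-1,3-oxazolidin-2-one | O=C1N[C@@H](Cc2ccccc2)CO1 | starting material
3 | (S)-4-benzyl-3-(3-methylbutanoyl)-1,3-oxazolidin-2-one | CC(C)CC(=O)N1[C@@H](Cc2ccccc2)COC1=O | intermediate
4 | (S)-4-benzyl-3-[(R)-2-(benzyloxymethyl)-3-methylbutanoyl]-1,3-oxazolidin-2-one | O=C(N1[C@@H](Cc2ccccc2)COC1=O)[C@H](C(C)C)COCc3ccccc3 | intermediate
5 | (R)-2-(benzyloxymethyl)-3-methylbutanoic acid | OC(=O)[C@H](C(C)C)COCc1ccccc1 | intermediate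
6 | methyl (R)-4-(benzyloxymethyl)-5-methyl-3-oxohexanoate | COC(=O)CC(=O)[C@H](C(C)C)COCc1ccccc1 | intermediate
7 | methyl (3R,4R)-4-(benzyloxymethyl)-3-hydroxy-5-methylhexanoate | COC(=O)C[C@@H](O)[C@H](C(C)C)COCc1ccccc1 | intermediate
8 | tert-butyl (5R,6R)-6-(benzyloxymethyl)-5-hydroxy-7-methyl-3-oxooctanoate | CC(C)(C)OC(=O)CC(=O)C[C@@H](O)[C@H](C(C)C)COCc1ccccc1 | intermediate
9 | (6R)-6-[(2R)-1-(benzyloxy)-3-methylbutan-2-yl]-4-hydroxy-5,6-dihydro-2H-pyran-2-one | OC1=CC(=O)O[C@H](C1)[C@H](C(C)C)COCc2ccccc2 | intermediate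
10 | (2R)-2-[(2R)-1-(benzyloxy)-3-methylbutan-2-yl]-6-oxo-3,6-dihydro-2H-pyran-4-yl trifluoromethanesulfonate | FC(F)(F)S(=O)(=O)OC1=CC(=O)O[C@H](C1)[C@H](C(C)C)COCc2ccccc2 | intermediate
11 | methyl (2R)-2-[(2R)-1-(benzyloxy)-3-methylbutan-2-yl]-6-oxo-3,6-dihydro-2H-pyran-4-carboxylate | COC(=O)C1=CC(=O)O[C@H](C1)[C@H](C(C)C)COCc2ccccc2 | intermediate
12 | methyl (2R)-2-[(2R)-1-hydroxy-3-methylbutan-2-yl]-6-oxo-3,6-dihydro-2H-pyran-4-carboxylate | COC(=O)C1=CC(=O)O[C@H](C1)[C@H](C(C)C)CO | intermediate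
13 | methyl (2R)-2-[(2S)-1-iodo-3-methylbutan-2-yl]-6-oxo-3,6-dihydro-2H-pyran-4-carboxylate | COC(=O)C1=CC(=O)O[C@H](C1)[C@H](C(C)C)CI | intermediate
14 | methyl (R)-3-hydroxy-2-methylpropanoate | COC(=O)[C@H](C)CO | starting material
15 | methyl (S)-3-iodo-2-methylpropanoate | COC(=O)[C@H](C)CI | intermediate
16 | (E)-but-2-enoyl chloride | C/C=C/C(Cl)=O | starting material
17 | [(S)-3-methoxy-2-methyl-3-oxopropyl]zinc iodide | COC(=O)[C@H](C)C[Zn]I | intermediate
18 | methyl (R,E)-2-methyl-4-oxohept-5-enoate | COC(=O)[C@H](C)CC(=O)/C=C/C | intermediate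
19 | methyl (2R,4R,E)-4-hydroxy-2-methylhept-5-enoate | COC(=O)[C@H](C)C[C@H](/C=C/C)O | intermediate
20 | methyl (2R,4R,E)-2-methyl-4-(triethylsilyloxy)hept-5-enoate | COC(=O)[C@H](C)C[C@H](/C=C/C)O[Si](CC)(CC)CC | intermediate
21 | S-ethyl (2R,4R,E)-2-methyl-4-(triethylsilyloxy)hept-5-enethioate | CCSC(=O)[C@H](C)C[C@H](/C=C/C)O[Si](CC)(CC)CC | intermediate
22 | alkylzinc iodide from 13 (zinc on C5) | COC(=O)C1=CC(=O)O[C@H](C1)[C@H](C(C)C)C[Zn]I | intermediate
23 | methyl (2R)-2-[(3S,6R,8R,9E)-2,6-dimethyl-5-oxo-8-(triethylsilyloxy)undec-9-en-3-yl]-6-oxo-3,6-dihydro-2H-pyran-4-carboxylate | COC(=O)C1=CC(=O)O[C@H](C1)[C@H](C(C)C)CC(=O)[C@H](C)C[C@H](/C=C/C)O[Si](CC)(CC)CC | intermediate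
24 | C6 1,3-dioxolane of 23 (dienophile) | COC(=O)C1=CC(=O)O[C@H](C1)[C@H](C(C)C)CC2(OCCO2)[C@H](C)C[C@H](/C=C/C)O[Si](CC)(CC)CC | intermediate
25 | but-2-ynal | CC#CC=O | starting material
26 | 1,1-dibromopent-1-en-3-yne | CC#CC=C(Br)Br | intermediate
27 | 4,4,5,5-tetramethyl-2-(prop-1-en-2-yl)-1,3,2-dioxaborolane | CC(=C)B1OC(C)(C)C(C)(C)O1 | starting material
28 | (Z)-3-bromo-2-methylhepta-1,3-dien-5-yne | CC#C/C=C(/C(C)=C)Br | intermediate
29 | dienyl lithium from 28 | CC#C/C=C(/C(C)=C)[Li] | intermediate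
30 | (Z)-2-(prop-1-en-2-yl)hex-2-en-4-yn-1-ol | CC#C/C=C(/C(C)=C)CO | intermediate
31 | triisopropylsilyl ether of 30 (diene) | CC#C/C=C(/C(C)=C)CO[Si](C(C)C)(C(C)C)C(C)C | intermediate
32 | cycloadduct: cyclohexene cis-fused to the C13–O–C3 lactone, C18 prop-1-ynyl; C1, C14, C18 as in the target, C3 (R), C9 (R) | COC(=O)[C@]12C[C@H]([C@H](C(C)C)CC3(OCCO3)[C@H](C)C[C@H](/C=C/C)O[Si](CC)(CC)CC)OC(=O)[C@H]1CC(C)=C(CO[Si](C(C)C)(C(C)C)C(C)C)[C@H]2C#CC | intermediate
33 | alkenylzirconocene chloride from 32 (zirconium on C20) | COC(=O)[C@]12C[C@H]([C@H](C(C)C)CC3(OCCO3)[C@H](C)C[C@H](/C=C/C)O[Si](CC)(CC)CC)OC(=O)[C@H]1CC(C)=C(CO[Si](C(C)C)(C(C)C)C(C)C)[C@H]2/C=C(\C)[Zr](Cl)(C1C=CC=C1)C1C=CC=C1 | intermediate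
34 | cycloadduct with (E)-2-iodoprop-1-enyl on C18 | COC(=O)[C@]12C[C@H]([C@H](C(C)C)CC3(OCCO3)[C@H](C)C[C@H](/C=C/C)O[Si](CC)(CC)CC)OC(=O)[C@H]1CC(C)=C(CO[Si](C(C)C)(C(C)C)C(C)C)[C@H]2/C=C(\C)I | intermediate
35 | lithium salt of the C3-hydroxy C13-carboxylate (lactone opened) | COC(=O)[C@]1(C[C@@H](O)[C@H](C(C)C)CC2(OCCO2)[C@H](C)C[C@H](/C=C/C)O[Si](CC)(CC)CC)[C@@H](C([O-])=O)CC(C)=C(CO[Si](C(C)C)(C(C)C)C(C)C)[C@H]1/C=C(\C)I.[Li+] | intermediate
36 | C3 TBS ether, C13 TBS ester | COC(=O)[C@]1(C[C@@H](O[Si](C)(C)C(C)(C)C)[C@H](C(C)C)CC2(OCCO2)[C@H](C)C[C@H](/C=C/C)O[Si](CC)(CC)CC)[C@@H](C(=O)O[Si](C)(C)C(C)(C)C)CC(C)=C(CO[Si](C(C)C)(C(C)C)C(C)C)[C@H]1/C=C(\C)I | intermediate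
37 | C13 acid, C3 OTBS, C9 OTES | COC(=O)[C@]1(C[C@@H](O[Si](C)(C)C(C)(C)C)[C@H](C(C)C)CC2(OCCO2)[C@H](C)C[C@H](/C=C/C)O[Si](CC)(CC)CC)[C@@H](C(O)=O)CC(C)=C(CO[Si](C(C)C)(C(C)C)C(C)C)[C@H]1/C=C(\C)I | intermediate
38 | seco acid: C13 acid, C9 hydroxyl (R), C3 OTBS | COC(=O)[C@]1(C[C@@H](O[Si](C)(C)C(C)(C)C)[C@H](C(C)C)CC2(OCCO2)[C@H](C)C[C@H](/C=C/C)O)[C@@H](C(O)=O)CC(C)=C(CO[Si](C(C)C)(C(C)C)C(C)C)[C@H]1/C=C(\C)I | intermediate
39 | mixed 2,4,6-trichlorobenzoic anhydride of 38 | COC(=O)[C@]1(C[C@@H](O[Si](C)(C)C(C)(C)C)[C@H](C(C)C)CC2(OCCO2)[C@H](C)C[C@H](/C=C/C)O)[C@@H](C(=O)OC(=O)c2c(Cl)cc(Cl)cc2Cl)CC(C)=C(CO[Si](C(C)C)(C(C)C)C(C)C)[C@H]1/C=C(\C)I | intermediate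
40 | 12-membered lactone (C13–O–C9) fused to the cyclohexene | COC(=O)[C@]12C[C@@H](O[Si](C)(C)C(C)(C)C)[C@H](C(C)C)CC3(OCCO3)[C@H](C)C[C@H](/C=C/C)OC(=O)[C@H]1CC(C)=C(CO[Si](C(C)C)(C(C)C)C(C)C)[C@H]2/C=C(\C)I | intermediate
41 | exo-methylene macrocyclic enol ether (key-step precursor): 12-membered ring, C13(=CH2)–O–C9, C9 (R) with E-propenyl, C3 OTBS, C6 dioxolane | COC(=O)[C@]12C[C@@H](O[Si](C)(C)C(C)(C)C)[C@H](C(C)C)CC3(OCCO3)[C@H](C)C[C@H](/C=C/C)OC(=C)[C@H]1CC(C)=C(CO[Si](C(C)C)(C(C)C)C(C)C)[C@H]2/C=C(\C)I | intermediate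
42 | upper-ring C13 ketone (key-step product): 14-membered carbocycle, new C11 methyl centre, E-C9=C10 | COC(=O)[C@]12C[C@@H](O[Si](C)(C)C(C)(C)C)[C@H](C(C)C)CC3(OCCO3)[C@H](C)C/C=C/[C@H](C)CC(=O)[C@H]1CC(C)=C(CO[Si](C(C)C)(C(C)C)C(C)C)[C@H]2/C=C(\C)I | intermediate
43 | geraniol | CC(C)=CCC/C(C)=C/CO | starting material
44 | (2R,3R)-2,3-epoxygeraniol | OC[C@H]1O[C@]1(C)CCC=C(C)C | intermediate
45 | Payne-rearranged terminal epoxide (present as its lithium alkoxide): (2R)-6-methyl-2-[(2S)-oxiran-2-yl]hept-5-en-2-ol | C1O[C@@H]1[C@](C)(O)CCC=C(C)C | intermediate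
46 | (3S,4R)-4,8-dimethylnona-1,7-diene-3,4-diol | C=C[C@H](O)[C@](C)(O)CCC=C(C)C | intermediate
47 | 4-methoxybenzylidene acetal of 46 | C=C[C@@H]1OC(c2ccc(OC)cc2)O[C@]1(C)CCC=C(C)C | intermediate
48 | (3S,4R)-4-(4-methoxybenzyloxy)-4,8-dimethylnona-1,7-dien-3-ol | C=C[C@H](O)[C@](C)(OCc1ccc(OC)cc1)CCC=C(C)C | intermediate
49 | (2E,6R,7S)-7-hydroxy-6-(4-methoxybenzyloxy)-2,6-dimethylnona-2,8-dien-1-ol | C=C[C@H](O)[C@](C)(OCc1ccc(OC)cc1)CC/C=C(\C)CO | intermediate
50 | (2S,3S)-2,3-epoxide of 49 | C=C[C@H](O)[C@](C)(OCc1ccc(OC)cc1)CC[C@@H]1O[C@@]1(C)CO | intermediate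
51 | (2S)-2-[(2R,5R,6S)-6-ethenyl-5-(4-methoxybenzyloxy)-5-methyloxan-2-yl]propane-1,2-diol | C=C[C@@H]1O[C@H](CC[C@@]1(C)OCc2ccc(OC)cc2)[C@@](C)(O)CO | intermediate
52 | 1-[(2R,5R,6S)-6-ethenyl-5-(4-methoxybenzyloxy)-5-methyloxan-2-yl]ethanone | C=C[C@@H]1O[C@H](CC[C@@]1(C)OCc2ccc(OC)cc2)C(C)=O | intermediate
53 | 1-[(2R,5R,6S)-6-ethenyl-5-hydroxy-5-methyloxan-2-yl]ethanone | C=C[C@@H]1O[C@H](CC[C@@]1(C)O)C(C)=O | intermediate
54 | saturated 14-membered C13 ketone (C11 S), C17 CH2OTIPS | COC(=O)[C@]12C[C@@H](O[Si](C)(C)C(C)(C)C)[C@H](C(C)C)CC3(OCCO3)[C@H](C)CCC[C@H](C)CC(=O)[C@H]1CC(C)=C(CO[Si](C(C)C)(C(C)C)C(C)C)[C@H]2/C=C(\C)I | intermediate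
55 | C31 primary allylic alcohol | COC(=O)[C@]12C[C@@H](O[Si](C)(C)C(C)(C)C)[C@H](C(C)C)CC3(OCCO3)[C@H](C)CCC[C@H](C)CC(=O)[C@H]1CC(C)=C(CO)[C@H]2/C=C(\C)I | intermediate
56 | C31 enal | COC(=O)[C@]12C[C@@H](O[Si](C)(C)C(C)(C)C)[C@H](C(C)C)CC3(OCCO3)[C@H](C)CCC[C@H](C)CC(=O)[C@H]1CC(C)=C(C=O)[C@H]2/C=C(\C)I | intermediate
57 | dilithium aldolate (C31 and C28 alkoxides; C31 epimers) | COC(=O)[C@]12C[C@@H](O[Si](C)(C)C(C)(C)C)[C@H](C(C)C)CC3(OCCO3)[C@H](C)CCC[C@H](C)CC(=O)[C@H]1CC(C)=C(C([O-])CC(=O)[C@H]3CC[C@@](C)([O-])[C@H](C=C)O3)[C@H]2/C=C(\C)I.[Li+].[Li+] | intermediate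
58 | aldol adduct, C31 and C28 trimethylsilyl ethers (C31 epimers) | COC(=O)[C@]12C[C@@H](O[Si](C)(C)C(C)(C)C)[C@H](C(C)C)CC3(OCCO3)[C@H](C)CCC[C@H](C)CC(=O)[C@H]1CC(C)=C(C(O[Si](C)(C)C)CC(=O)[C@H]3CC[C@@](C)(O[Si](C)(C)C)[C@H](C=C)O3)[C@H]2/C=C(\C)I | intermediate
59 | C29 magnesium alkoxide after methyl addition (C31 epimers) | COC(=O)[C@]12C[C@@H](O[Si](C)(C)C(C)(C)C)[C@H](C(C)C)CC3(OCCO3)[C@H](C)CCC[C@H](C)CC(=O)[C@H]1CC(C)=C(C(O[Si](C)(C)C)C[C@](C)(O[Mg]Br)[C@H]3CC[C@@](C)(O[Si](C)(C)C)[C@H](C=C)O3)[C@H]2/C=C(\C)I | intermediate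
60 | triol: C29 (S) and C28 tertiary alcohols, C31 alcohol (epimers) | COC(=O)[C@]12C[C@@H](O[Si](C)(C)C(C)(C)C)[C@H](C(C)C)CC3(OCCO3)[C@H](C)CCC[C@H](C)CC(=O)[C@H]1CC(C)=C(C(O)C[C@](C)(O)[C@H]3CC[C@@](C)(O)[C@H](C=C)O3)[C@H]2/C=C(\C)I | intermediate
61 | C31 enone with C29 hydroxyl | COC(=O)[C@]12C[C@@H](O[Si](C)(C)C(C)(C)C)[C@H](C(C)C)CC3(OCCO3)[C@H](C)CCC[C@H](C)CC(=O)[C@H]1CC(C)=C(C(=O)C[C@](C)(O)[C@H]3CC[C@@](C)(O)[C@H](C=C)O3)[C@H]2/C=C(\C)I | intermediate
62 | diethylborinate chelate of 61 (boron on the C29 oxygen) | COC(=O)[C@]12C[C@@H](O[Si](C)(C)C(C)(C)C)[C@H](C(C)C)CC3(OCCO3)[C@H](C)CCC[C@H](C)CC(=O)[C@H]1CC(C)=C(C(=O)C[C@](C)(OB(CC)CC)[C@H]3CC[C@@](C)(O)[C@H](C=C)O3)[C@H]2/C=C(\C)I | intermediate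
63 | syn-1,3-diol, C31 (R), C29 (S) | COC(=O)[C@]12C[C@@H](O[Si](C)(C)C(C)(C)C)[C@H](C(C)C)CC3(OCCO3)[C@H](C)CCC[C@H](C)CC(=O)[C@H]1CC(C)=C([C@H](O)C[C@](C)(O)[C@H]3CC[C@@](C)(O)[C@H](C=C)O3)[C@H]2/C=C(\C)I | intermediate
64 | B-alkyl-9-BBN adduct of 63 (boron on C21; hydroxyls drawn free) | COC(=O)[C@]12C[C@@H](O[Si](C)(C)C(C)(C)C)[C@H](C(C)C)CC3(OCCO3)[C@H](C)CCC[C@H](C)CC(=O)[C@H]1CC(C)=C([C@H](O)C[C@](C)(O)[C@H]3CC[C@@](C)(O)[C@H](CCB4C5CCCC4CCC5)O3)[C@H]2/C=C(\C)I | intermediate
65 | bis-macrocycle: upper 14-membered carbocycle and closed lower macrocycle; C3 OTBS, C6 dioxolane, C31 hydroxyl | COC(=O)[C@]12C[C@@H](O[Si](C)(C)C(C)(C)C)[C@H](C(C)C)CC3(OCCO3)[C@H](C)CCC[C@H](C)CC(=O)[C@H]1CC(C)=C1[C@H]2/C=C(\C)CC[C@@H]2O[C@H](CC[C@@]2(C)O)[C@@](C)(O)C[C@H]1O | intermediate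
66 | C31 acetate of 65 | COC(=O)[C@]12C[C@@H](O[Si](C)(C)C(C)(C)C)[C@H](C(C)C)CC3(OCCO3)[C@H](C)CCC[C@H](C)CC(=O)[C@H]1CC(C)=C1[C@H]2/C=C(\C)CC[C@@H]2O[C@H](CC[C@@]2(C)O)[C@@](C)(O)C[C@H]1OC(C)=O | intermediate
67 | C3 alcohol | COC(=O)[C@]12C[C@@H](O)[C@H](C(C)C)CC3(OCCO3)[C@H](C)CCC[C@H](C)CC(=O)[C@H]1CC(C)=C1[C@H]2/C=C(\C)CC[C@@H]2O[C@H](CC[C@@]2(C)O)[C@@](C)(O)C[C@H]1OC(C)=O | intermediate
68 | C3 ketone, C6 dioxolane | COC(=O)[C@]12CC(=O)[C@H](C(C)C)CC3(OCCO3)[C@H](C)CCC[C@H](C)CC(=O)[C@H]1CC(C)=C1[C@H]2/C=C(\C)CC[C@@H]2O[C@H](CC[C@@]2(C)O)[C@@](C)(O)C[C@H]1OC(C)=O | intermediate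
69 | CNP0136131.1 | COC(=O)[C@]12CC(=O)[C@H](C(C)C)CC(=O)[C@H](C)CCC[C@H](C)CC(=O)[C@H]1CC(C)=C1[C@H]2/C=C(\C)CC[C@@H]2O[C@H](CC[C@@]2(C)O)[C@@](C)(O)C[C@H]1OC(C)=O | target

**Counts**

Total steps: 49. Longest linear sequence: 32 steps (steps 1–11, 17, 18, 23–29, 38–49).

**Steps most likely to fail**

1. Step 29 (Claisen ring expansion). The shift may pass through the conformer with the ring chain axial on C9, which gives the Z alkene and the C11 epimer, or the strained enol ether may isomerise or eliminate before it rearranges. Fallback, setting out from 37: the C13 acid is condensed with Meldrum's acid (EDC, DMAP, CH2Cl2) to give the acyl Meldrum's acid F1, and HF·pyridine removes the C9 triethylsilyl group to give the C9 alcohol F2. Heating F2 in toluene at 100 °C at high dilution expels acetone and CO2, and the acylketene is trapped by the C9 hydroxyl as the 14-membered β-keto lactone F3. Further heating in xylene at 150 °C takes the enol of F3 through a decarboxylative Claisen (Carroll) shift in a larger, less constrained ring, with the same suprafacial transfer from C9 to C11, and rejoins the route at 42. This path also does without steps 27 and 28, so it covers over-methylenation of the C1 ester in step 28 as well.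

2. Step 23 (Diels–Alder union). The long-chain dienophile may react too slowly at a temperature the diene tolerates, or regio-, endo- and facial selectivity may each be incomplete, giving isomer mixtures. Fallback, setting out from 13 and 31: the cycloaddition is run on the small iodide 13 (toluene, 100 °C, or Me2AlCl, CH2Cl2, −40 °C, which this chain-free lactone tolerates) to give the iodide cycloadduct F4, whose isomers are easier to separate. Zinc insertion then gives the alkylzinc iodide F5, Fukuyama coupling with 21 gives the C6 ketone F6, and ketalisation as in step 18 rejoins the route at 32.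

3. Step 24 (hydrozirconation–iodination). Cp2Zr(H)Cl may reduce the δ-lactone or add to the propenyl group, and regiocontrol on the internal alkyne may be incomplete. Fallback, setting out from 31: the carbonyl-free dienyne is hydrozirconated (Cp2Zr(H)Cl, THF) to the dienylzirconocene chloride F7 and iodinated to the iodotriene F8. Cycloaddition of F8 with 24 under the conditions of step 23 rejoins the route at 34.

**Further compounds**

F1 | step 29 | acyl Meldrum's acid from 37 (enol form; C9 OTES) | COC(=O)[C@]1(C[C@@H](O[Si](C)(C)C(C)(C)C)[C@H](C(C)C)CC2(OCCO2)[C@H](C)C[C@H](/C=C/C)O[Si](CC)(CC)CC)[C@@H](C(O)=C2C(=O)OC(C)(C)OC2=O)CC(C)=C(CO[Si](C(C)C)(C(C)C)C(C)C)[C@H]1/C=C(\C)I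
F2 | step 29 | C9 alcohol of F1 | COC(=O)[C@]1(C[C@@H](O[Si](C)(C)C(C)(C)C)[C@H](C(C)C)CC2(OCCO2)[C@H](C)C[C@H](/C=C/C)O)[C@@H](C(O)=C2C(=O)OC(C)(C)OC2=O)CC(C)=C(CO[Si](C(C)C)(C(C)C)C(C)C)[C@H]1/C=C(\C)I
F3 | step 29 | 14-membered β-keto lactone (C13(=O)–CH2–C(=O)–O–C9) | COC(=O)[C@]12C[C@@H](O[Si](C)(C)C(C)(C)C)[C@H](C(C)C)CC3(OCCO3)[C@H](C)C[C@H](/C=C/C)OC(=O)CC(=O)[C@H]1CC(C)=C(CO[Si](C(C)C)(C(C)C)C(C)C)[C@H]2/C=C(\C)I
F4 | step 23 | cycloadduct of 13 and 31 (C5 iodide) | COC(=O)[C@]12C[C@H]([C@H](C(C)C)CI)OC(=O)[C@H]1CC(C)=C(CO[Si](C(C)C)(C(C)C)C(C)C)[C@H]2C#CC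
F5 | step 23 | alkylzinc iodide from F4 | COC(=O)[C@]12C[C@H]([C@H](C(C)C)C[Zn]I)OC(=O)[C@H]1CC(C)=C(CO[Si](C(C)C)(C(C)C)C(C)C)[C@H]2C#CC
F6 | step 23 | C6 ketone of the cycloadduct | COC(=O)[C@]12C[C@H]([C@H](C(C)C)CC(=O)[C@H](C)C[C@H](/C=C/C)O[Si](CC)(CC)CC)OC(=O)[C@H]1CC(C)=C(CO[Si](C(C)C)(C(C)C)C(C)C)[C@H]2C#CC
F7 | step 24 | dienylzirconocene chloride from 31 | C\C(=C/C=C(/C(C)=C)CO[Si](C(C)C)(C(C)C)C(C)C)[Zr](Cl)(C1C=CC=C1)C1C=CC=C1
F8 | step 24 | iodotriene: triisopropylsilyl ether of (2Z,4E)-5-iodo-2-(prop-1-en-2-yl)hexa-2,4-dien-1-ol | C\C(I)=C/C=C(/C(C)=C)CO[Si](C(C)C)(C(C)C)C(C)C
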